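**Assumption:** the SMILES is read as (2S,3R,4R)-4-(3-hydroxy-4-methoxyphenyl)-6,7-dimethoxy-2,3-dimethyl-3,4-dihydronaphthalen-1(2H)-one (2,3-trans, 3,4-cis). Tetralone numbering is used throughout (C1 = carbonyl carbon, C4 = aryl-bearing carbon; ring A = dimethoxybenzo ring, ring B = carbocycle).

## Retrosynthetic overview

- The C1 ketone comes from a benzylic alcohol; the C4–H bond comes from hydrogenolysis (with inversion) of the bis-benzylic C4–O bond of a 1,4-epoxy-tetrahydronaphthalene, which also frees the phenol.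
- The C3 methyl comes from a C3 formyl group.
- The oxygen-bridged ring B comes from an enantioselective iminium-catalysed Diels–Alder reaction of a 1-aryl-isobenzofuran (C1 and C4 termini) with (E)-crotonaldehyde (C2 and C3). The isobenzofuran is generated from an acyclic hydroxy acetal in the same flask.
- The hydroxy acetal comes from the 6-bromoveratraldehyde acetal (ring A) and O-benzylisovanillin (pendant ring).
- Ring order: both benzene rings are bought; the furan ring and then ring B with its oxygen bridge form in one operation; the bridge ring is opened two steps later.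

## Route

Step 1
Reactants: 1 6-bromoveratraldehyde (2-bromo-4,5-dimethoxybenzaldehyde)
Product: 2 bromo acetal 1-bromo-2-(dimethoxymethyl)-4,5-dimethoxybenzene
Conditions: HC(OMe)3 (3 equiv), p-toluenesulfonic acid monohydrate (2 mol %), MeOH, 60 °C; Et3N quench
Reagents that add atoms: trimethyl orthoformate, COC(OC)OC; methanol (solvent, exchanges with the orthoformate), CO
Why: acid-catalysed acetalization masks the aldehyde so the aryl bromide can be lithiated; no stereocenter is formed.

Step 2
Reactants: 2 bromo acetal; 3 O-benzylisovanillin (3-(benzyloxy)-4-methoxybenzaldehyde)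
Product: 5 hydroxy acetal rac-[3-(benzyloxy)-4-methoxyphenyl][2-(dimethoxymethyl)-4,5-dimethoxyphenyl]methanol, via aryllithium 4 (not isolated)
Conditions: n-BuLi (1.05 equiv), THF, −78 °C, 30 min; then 3, −78 → 0 °C; H2O quench; used crude (kept free of acid)
Reagents that add atoms: none
Why: bromine–lithium exchange followed by 1,2-addition of the aryllithium to the aldehyde; the new carbinol centre is racemic and irrelevant because it becomes sp2 in step 3.

Step 3
Reactants: 5 hydroxy acetal; 6 (E)-crotonaldehyde ((2E)-but-2-enal)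
Product: 9 exo aldehyde (1R,2S,3S,4R)-1-[3-(benzyloxy)-4-methoxyphenyl]-6,7-dimethoxy-3-methyl-1,2,3,4-tetrahydro-1,4-epoxynaphthalene-2-carbaldehyde, via cyclic acetal 7 (not isolated), via isobenzofuran 8 (not isolated)
Conditions: CF3CO2H (5 mol %), MeCN, 23 °C, 20 min, Ar, dark; then 6 (3 equiv), (5R)-5-benzyl-2,2,3-trimethylimidazolidin-4-one hydrochloride (first-generation MacMillan imidazolidinone, 20 mol %), H2O (2 vol %), −20 → 0 °C, 24 h
Reagents that add atoms: none
Why: Proposed new method: trace acid closes 5 to cyclic acetal 7 and eliminates methanol to isobenzofuran 8 (first new ring), which is trapped in the same pot by the (E)-iminium ion of 6 and the imidazolidinone in an exo-selective Diels–Alder reaction (second new ring, the oxygen-bridged ring B); the benzyl group of the (5R)-catalyst blocks one face of the iminium, so the two dienophile carbons (later C2 and C3) are set in the required absolute sense with methyl and formyl trans (from the E-alkene), the unsubstituted furan terminus bonds to the iminium β-carbon (ortho-type regiochemistry, formyl carbon next to the aryl bridgehead), and the bridgeheads follow from suprafacial addition; the closest known reactions are the acid-induced generation and in situ trapping of isobenzofurans from o-(α-hydroxybenzyl)benzaldehyde acetals and the imidazolidinone-catalysed Diels–Alder reaction of 1,3-diphenylisobenzofuran with crotonaldehyde (exo, high ee).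

Step 4
Reactants: 9 exo aldehyde
Product: 11 dimethyl oxa-bridged tricycle (1R,2S,3S,4R)-1-[3-(benzyloxy)-4-methoxyphenyl]-6,7-dimethoxy-2,3-dimethyl-1,2,3,4-tetrahydro-1,4-epoxynaphthalene, via tosylhydrazone 10 (not isolated)
Conditions: TsNHNH2 (1.05 equiv), THF, 23 °C, concentrate; catecholborane (2 equiv), CHCl3, 0 °C; then NaOAc·3H2O, 50 °C
Reagents that add atoms: none
Why: Caglioti–Kabalka tosylhydrazone reduction (hydroboration of C=N, acetate-triggered loss of sulfinate, then N2 from the diazene) turns CHO into CH3 under near-neutral conditions that spare the α-stereocenter, the acid-labile oxygen bridge and the benzyl ether; no new stereocenter.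

Step 5
Reactants: 11 dimethyl oxa-bridged tricycle
Product: 12 tetralol (1R,2S,3R,4R)-4-(3-hydroxy-4-methoxyphenyl)-6,7-dimethoxy-2,3-dimethyl-1,2,3,4-tetrahydronaphthalen-1-ol
Conditions: H2 (1 atm), Pd/C (10 wt % Pd on carbon, 10 mol % Pd), EtOAc/EtOH 1:1, 23 °C; stopped at full conversion
Reagents that add atoms: none
Why: heterogeneous hydrogenolysis cleaves the strained tertiary bis-benzylic C4–O bond and the O-benzyl ether; on palladium, benzylic C–O hydrogenolysis runs with inversion, so hydrogen enters anti to the bridge oxygen and the aryl group ends up cis to the exo C3 methyl (C4 = R), while C1 keeps its oxygen and C2/C3 are untouched.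

Step 6
Reactants: 12 tetralol
Product: 13 target (2S,3R,4R)-4-(3-hydroxy-4-methoxyphenyl)-6,7-dimethoxy-2,3-dimethyl-3,4-dihydronaphthalen-1(2H)-one
Conditions: activated MnO2 (10 equiv), CH2Cl2, 23 °C
Reagents that add atoms: none
Why: MnO2 oxidation of the electron-rich benzylic secondary alcohol to the aryl ketone tolerates the free phenol; C2 already has the thermodynamically favoured trans (diequatorial) arrangement, so no stereocenter is at risk.

## Compound list

1 | 2-bromo-4,5-dimethoxybenzaldehyde (6-bromoveratraldehyde) | O=Cc1cc(OC)c(OC)cc1Br | starting material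
2 | 1-bromo-2-(dimethoxymethyl)-4,5-dimethoxybenzene | COC(OC)c1cc(OC)c(OC)cc1Br | intermediate
3 | 3-(benzyloxy)-4-methoxybenzaldehyde (O-benzylisovanillin) | COc1ccc(C=O)cc1OCc1ccccc1 | starting material
4 | [2-(dimethoxymethyl)-4,5-dimethoxyphenyl]lithium | [Li]c1cc(OC)c(OC)cc1C(OC)OC | intermediate (not isolated)
5 | rac-[3-(benzyloxy)-4-methoxyphenyl][2-(dimethoxymethyl)-4,5-dimethoxyphenyl]methanol | COc1ccc(C(O)c2cc(OC)c(OC)cc2C(OC)OC)cc1OCc1ccccc1 | intermediate
6 | (2E)-but-2-enal | C/C=C/C=O | starting material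
7 | 1-[3-(benzyloxy)-4-methoxyphenyl]-3,5,6-trimethoxy-1,3-dihydro-2-benzofuran (diastereomer mixture) | COC1OC(c2ccc(OC)c(OCc3ccccc3)c2)c2cc(OC)c(OC)cc12 | intermediate (not isolated)
8 | 1-[3-(benzyloxy)-4-methoxyphenyl]-5,6-dimethoxy-2-benzofuran | COc1ccc(cc1OCc1ccccc1)C1=C2C=C(OC)C(OC)=CC2=CO1 | intermediate (not isolated)
9 | (1R,2S,3S,4R)-1-[3-(benzyloxy)-4-methoxyphenyl]-6,7-dimethoxy-3-methyl-1,2,3,4-tetrahydro-1,4-epoxynaphthalene-2-carbaldehyde | O=C[C@H]1[C@H](C)[C@H]2O[C@]1(c1ccc(OC)c(OCc3ccccc3)c1)c1cc(OC)c(OC)cc12 | intermediate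
10 | N'-[(E)-{(1R,2R,3S,4R)-1-[3-(benzyloxy)-4-methoxyphenyl]-6,7-dimethoxy-3-methyl-1,2,3,4-tetrahydro-1,4-epoxynaphthalen-2-yl}methylidene]-4-methylbenzenesulfonohydrazide | Cc1ccc(cc1)S(=O)(=O)N/N=C/[C@H]1[C@H](C)[C@H]2O[C@]1(c1ccc(OC)c(OCc3ccccc3)c1)c1cc(OC)c(OC)cc12 | intermediate (not isolated)
11 | (1R,2S,3S,4R)-1-[3-(benzyloxy)-4-methoxyphenyl]-6,7-dimethoxy-2,3-dimethyl-1,2,3,4-tetrahydro-1,4-epoxynaphthalene | C[C@H]1[C@H](C)[C@H]2O[C@]1(c1ccc(OC)c(OCc3ccccc3)c1)c1cc(OC)c(OC)cc12 | intermediate
12 | (1R,2S,3R,4R)-4-(3-hydroxy-4-methoxyphenyl)-6,7-dimethoxy-2,3-dimethyl-1,2,3,4-tetrahydronaphthalen-1-ol | COc1ccc([C@@H]2c3cc(OC)c(OC)cc3[C@H](O)[C@@H](C)[C@@H]2C)cc1O | intermediate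
13 | (2S,3R,4R)-4-(3-hydroxy-4-methoxyphenyl)-6,7-dimethoxy-2,3-dimethyl-3,4-dihydronaphthalen-1(2H)-one | COc1ccc([C@@H]2c3cc(OC)c(OC)cc3C(=O)[C@@H](C)[C@@H]2C)cc1O | target

## Step count and risks

Total step count: 6. Longest linear sequence: 6 steps (1 → 2 → 5 → 9 → 11 → 12 → 13).

**Step 3 (most likely to fail).** The 1-aryl-isobenzofuran may decompose or react with free crotonaldehyde in an uncatalysed background reaction, which would lower the ee, and regio- or exo/endo-selectivity may be incomplete.

**Step 4.** Hydrazone formation next to the quaternary bridgehead may be slow, and the α-centre could epimerize. The fallback replaces the hydrazone route by hydride displacement; it sets out from 9 and returns at 11. NaBH4 (MeOH, 0 °C) gives the primary alcohol F1, MsCl/Et3N gives the mesylate F2, and LiBHEt3 (THF, 0 → 23 °C) displaces the sulfonate to give 11.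

**Step 5.** The hydrogenolysis may proceed with retention (giving the C4 epimer) or over-reduce the C1 benzylic alcohol. The fallback switches from surface hydrogenolysis to an ionic reduction whose facial selectivity is set by the C3 stereocenter; it sets out from 11 and returns at 12. Et3SiH (3 equiv)/BF3·OEt2 in CH2Cl2 at −78 °C ionizes the C4–O bond to the doubly benzylic cation, and hydride adds anti to the C3 methyl to give the benzyl-protected tetralol F3. A brief neutral H2, Pd/C debenzylation then gives 12.

## Further compounds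

F1 | step 4 | [(1R,2R,3S,4R)-1-[3-(benzyloxy)-4-methoxyphenyl]-6,7-dimethoxy-3-methyl-1,2,3,4-tetrahydro-1,4-epoxynaphthalen-2-yl]methanol | OC[C@H]1[C@H](C)[C@H]2O[C@]1(c1ccc(OC)c(OCc3ccccc3)c1)c1cc(OC)c(OC)cc12
F2 | step 4 | [(1R,2R,3S,4R)-1-[3-(benzyloxy)-4-methoxyphenyl]-6,7-dimethoxy-3-methyl-1,2,3,4-tetrahydro-1,4-epoxynaphthalen-2-yl]methyl methanesulfonate | CS(=O)(=O)OC[C@H]1[C@H](C)[C@H]2O[C@]1(c1ccc(OC)c(OCc3ccccc3)c1)c1cc(OC)c(OC)cc12
F3 | step 5 | (1R,2S,3R,4R)-4-[3-(benzyloxy)-4-methoxyphenyl]-6,7-dimethoxy-2,3-dimethyl-1,2,3,4-tetrahydronaphthalen-1-ol | COc1ccc([C@@H]2c3cc(OC)c(OC)cc3[C@H](O)[C@@H](C)[C@@H]2C)cc1OCc1ccccc1
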